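The easy step comes first: percentages of the charge become concentrations, which show how much solid substrate has entered solution.

in all of them: enzyme 20 µM

| flask | solid substrate | second substrate | remark | time |
|---|---|---|---|---|
| cedar | 0.10 M | 0.40 M | run made earlier |  |
| maple | 0.40 M | 0.40 M | run made earlier |  |
| flask | 0.20 M | 0.400 M |  | 30 min |

| run | time / min | product / % | starting material / % |
|---|---|---|---|
| cedar | 1.33 | 3 | 4 |
| cedar | 2.00 | 0 | 2 |
| cedar | 3.00 | 0 | 5 |
| cedar | 5.00 | 0 | 8 |
| cedar | 8.00 | 0 | 13 |
| cedar | 12.0 | 2 | 19 |
| cedar | 20.0 | 9 | 26 |
| maple | 1.33 | 0 | 1 |
| maple | 2.00 | 0 | 2 |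
| maple | 3.00 | 0 | 2 |
| maple | 5.00 | 2 | 2 |
| maple | 8.00 | 0 | 5 |
| maple | 12.0 | 1 | 5 |
| maple | 20.0 | 0 | 7 |

(standard deviation of a reading: 1.5 percentage points)



- solid, in amounts per volume of the solution: solid substrate
- at the start none of the solid substrate is in solution
- starting material is what solid substrate becomes in solution
- starting material means what is dissolved; the solid is not counted in it

 In cedar, starting material plus product comes to 21.0 mM at 12.0 min and 35.0 mM at 20.0 min. The later reading gives 1.75 mM min⁻¹, and this amount entering solution per litre and minute is the feed F.

Time is the first setting. By hand, dissolved material grows in proportion to it, and the two cedar readings fit this, with 1.75 mM min⁻¹ at the earlier reading. The solid charge is next: by hand, a constant F leaves the concentration unchanged, so the percentage falls as the charge rises. Maple, with the larger charge, reads 28.0 mM at 20.0 min, though a single reading there scatters by 6.00 mM. Second substrate and enzyme are charged alike in cedar and maple, so these two runs offer no comparison of either setting.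

- amount of product at 30 min, in percent of the solid substrate charged
- concentration of starting material in solution at 30 min, in percent of saturation

This reckoning puts 52.5 mM into solution in the flask by 30 min, or 26.2% of its charge. Cedar's last product gain, continued at 0.875 mM min⁻¹, gives 8.87% of product. This reckoning gives no figure for saturation. The forecast, by contrast, gives 8.5% and 25%, the second with the warning “this is poorly constrained”.

The flask gives 7.35% of product and stands at 33.1% of saturation.

    starting material + enzyme ⇌ starting complex (K = 7.80 L mol⁻¹, k = 7000 L mol⁻¹ s⁻¹)
    ternary complex → enzyme + product (k = 2.30 s⁻¹)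
    second substrate → decomposed reagent (k = 2.00 × 10⁻⁴ s⁻¹)
    solid substrate ⇌ starting material, rate k4*(cs4 - [starting material]) while solid is left; crystals form when [starting material] > cs4 (solubility = 0.110 M, k = 3.20 × 10⁻⁴ s⁻¹)
    second substrate + starting complex ⇌ ternary complex (K = 5.60 L mol⁻¹, k = 150 L mol⁻¹ s⁻¹)

At 30.0 min the flask makes starting material 2.20 times faster than it uses it up, each step taken net, and its solid stands at 74.4%, so 25.6% has left the solid against the 26.2% reckoned from F. In the neighbour flask charged with 0.50 M of solid substrate, F gives 10.5% dissolved by the same time, and that flask's solid stands at 89.8%, with product at 2.94%.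

(The numbers in the tables stem from a simulated flask for substances that don't exist; noise was put on by code.)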